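**Retrosynthetic overview**
- The target is opened at the C4(upper)–C6(lower) bond into two halves made from one monomer: a 4β-hydroxy electrophile and an all-cis 3,4-diol nucleophile; free phenols are released last by hydrogenolysis.
- Both halves come from one 2,3-cis-flavan-3-ol by C4 oxygenation, and C4 is inverted for the lower half by oxidation and reduction.
- The flavan-3-ol comes from a (2R)-flavan-3-one; a bulky hydride sets C3 from C2.
- Key step: the C4–C4a bond of the flavan-3-one is made from an α-oxo gold carbene (an α-keto cation equivalent at C4) and the electron-rich ring A carbon; ring C closes here.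
- The carbene precursor is an aryl propargyl ether made by copper-catalysed asymmetric propargylic etherification (sets C2) from 4-(benzyloxy)benzaldehyde, ethynylmagnesium bromide and ketal-protected pyrogallol; rings A and B are bought.

Assumption: flavan numbering is used; α is the face of ring C carrying the C2 aryl group of that unit and β the opposite face; the target is read as upper unit (2R,3R,4S), lower unit (2R,3R,4R), i.e. epioritin-(4β→6)-epioritin-4α-ol; the sense of induction of the pybox ligand in step 3 is assigned by analogy, and the antipodal ligand is used if it proves opposite.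

**Step 1**
Reactants: 1 pyrogallol; 2 dichlorodiphenylmethane
Product: 3 2,2-diphenyl-1,3-benzodioxol-4-ol
Conditions: Ph2CCl2 (1.05 equiv), Ph2O, 175 °C, 30 min
Reagents that add atoms: none
Why: Cyclic ketal formation (double substitution at the gem-dichloride) ties up two adjacent phenols as a five-membered ketal and leaves one phenol free, the future O1.

**Step 2**
Reactants: 4 4-(benzyloxy)benzaldehyde; 5 ethynylmagnesium bromide
Product: 7 rac-1-[4-(benzyloxy)phenyl]prop-2-yn-1-yl acetate, via bromomagnesium alkoxide 6 (not isolated)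
Conditions: HC≡CMgBr (1.2 equiv), THF, 0 °C; then Ac2O (1.5 equiv), 0 °C to rt
Reagents that add atoms: acetic anhydride, CC(=O)OC(C)=O
Why: Grignard 1,2-addition to the aldehyde followed by O-acylation of the alkoxide in the same flask; the product is racemic because the stereocentre is set in step 3.

**Step 3**
Reactants: 7 rac-1-[4-(benzyloxy)phenyl]prop-2-yn-1-yl acetate; 3 2,2-diphenyl-1,3-benzodioxol-4-ol
Product: 8 4-{[(1S)-1-[4-(benzyloxy)phenyl]prop-2-yn-1-yl]oxy}-2,2-diphenyl-1,3-benzodioxole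
Conditions: Cu(MeCN)4PF6 (5 mol %), (R,R)-Ph-pybox (6 mol %), i-Pr2NEt (1.2 equiv), 3 (1.2 equiv), CH2Cl2, −20 °C
Reagents that add atoms: none
Why: Copper-catalysed asymmetric propargylic substitution: the monovalent copper acetylide loses acetate to a copper-bound propargylic electrophile that the phenol attacks inside the chiral pybox pocket, converting both enantiomers of 7 into the S ether, which is the future 2R centre (only the CIP ranking changes on ring closure).

**Step 4 (key step)**
Reactants: 8 4-{[(1S)-1-[4-(benzyloxy)phenyl]prop-2-yn-1-yl]oxy}-2,2-diphenyl-1,3-benzodioxole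
Product: 10 (2R)-4'-benzyloxy-7,8-(diphenylmethylenedioxy)flavan-3-one, via alpha-oxo gold carbene 9 (not isolated)
Conditions: (Me4tBuXPhos)AuNTf2 (5 mol %), 2,6-dichloropyridine N-oxide (1.3 equiv), ClCH2CH2Cl, rt; crude ketone used at once
Reagents that add atoms: 2,6-dichloropyridine N-oxide, [O-][n+]1c(Cl)cccc1Cl
Why: Gold-catalysed alkyne oxidation then intramolecular Friedel–Crafts-type closure: the N-oxide oxidises the internal alkyne carbon on monovalent gold, making the terminal carbon an electrophilic α-keto carbene (reversed polarity for a ketone α-carbon), which is captured six-ring-wise by the arene carbon ortho to O1 and para to a ketal oxygen; the C2 stereocentre is not involved and is retained.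

**Step 5**
Reactants: 10 (2R)-4'-benzyloxy-7,8-(diphenylmethylenedioxy)flavan-3-one
Product: 11 (2R,3R)-2,3-cis-4'-benzyloxy-7,8-(diphenylmethylenedioxy)flavan-3-ol
Conditions: LiBH(s-Bu)3 (1.5 equiv), LiBr, THF, −78 °C; then H2O
Reagents that add atoms: none
Why: Substrate-controlled ketone reduction in which the bulky hydride attacks the face opposite the equatorial C2 aryl group, giving the axial 3α-OH cis to the aryl (3R).

**Step 6**
Reactants: 11 (2R,3R)-2,3-cis-4'-benzyloxy-7,8-(diphenylmethylenedioxy)flavan-3-ol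
Product: 13 (2R,3R,4S)-2,3-cis-3,4-trans-4'-benzyloxy-7,8-(diphenylmethylenedioxy)flavan-3,4-diol, via flavan-4-ylium hydroquinonate ion pair 12 (not isolated)
Conditions: DDQ (1.2 equiv), CH2Cl2/H2O 20:1, 0 °C to rt
Reagents that add atoms: water, O
Why: Oxidative benzylic C–H functionalisation: DDQ abstracts hydride from C4 to give the benzylic cation (stabilised by O1 and the 7-oxygen) paired with the DDQ-derived hydroquinone monoanion, and water adds anti to the axial 3-OH, giving the 4β-OH (4S).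

**Step 7**
Reactants: 13 (2R,3R,4S)-2,3-cis-3,4-trans-4'-benzyloxy-7,8-(diphenylmethylenedioxy)flavan-3,4-diol
Product: 14 (2R,3S)-2,3-cis-4'-benzyloxy-3-hydroxy-7,8-(diphenylmethylenedioxy)flavan-4-one
Conditions: activated MnO2 (15 equiv), CH2Cl2, rt; used at once
Reagents that add atoms: none
Why: Chemoselective MnO2 oxidation of the electron-rich benzylic alcohol leaves the non-benzylic 3-OH alone, and the neutral medium avoids epimerising the cis α-hydroxy ketone (the C3 descriptor changes to S by CIP ranking only).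

**Step 8**
Reactants: 14 (2R,3S)-2,3-cis-4'-benzyloxy-3-hydroxy-7,8-(diphenylmethylenedioxy)flavan-4-one
Product: 15 (2R,3R,4R)-2,3-cis-3,4-cis-4'-benzyloxy-7,8-(diphenylmethylenedioxy)flavan-3,4-diol
Conditions: NaBH4, CeCl3·7H2O, MeOH/THF, −20 °C
Reagents that add atoms: none
Why: Luche-type carbonyl reduction in which hydride enters axially from the β face, anti to the axial 3-OH and away from the C2 aryl, giving the equatorial 4α-OH (4R, all-cis).

**Step 9**
Reactants: 13 (2R,3R,4S)-2,3-cis-3,4-trans-4'-benzyloxy-7,8-(diphenylmethylenedioxy)flavan-3,4-diol; 15 (2R,3R,4R)-2,3-cis-3,4-cis-4'-benzyloxy-7,8-(diphenylmethylenedioxy)flavan-3,4-diol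
Product: 17 4',4'''-di-O-benzyl-7,8:7'',8''-bis-O-(diphenylmethylene)-epioritin-(4β→6)-epioritin-4α-ol, via flavan-4-ylium triflate ion pair 16 (not isolated)
Conditions: 13 (1 equiv, slow addition), 15 (3 equiv, excess recovered), TMSOTf (0.2 equiv), 4 Å MS, CH2Cl2, −40 to −20 °C
Reagents that add atoms: none
Why: Friedel–Crafts benzylation (interflavan coupling): TMSOTf ionises the pseudo-axial 4β-OH of 13, more readily than the equatorial 4α-OH of 15 or of the product, to the C4 cation with triflate as counter-ion, and C6 of 15 (ortho to the 7-oxygen, para to O1, not peri-hindered) attacks it anti to the axial 3-OH, setting the upper C4 aryl β (3,4-trans).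

**Step 10**
Reactants: 17 4',4'''-di-O-benzyl-7,8:7'',8''-bis-O-(diphenylmethylene)-epioritin-(4β→6)-epioritin-4α-ol
Product: 18 epioritin-(4β→6)-epioritin-4α-ol (CNP0391561.1)
Conditions: H2 (1 atm), Pd(OH)2/C, THF/MeOH 1:1, rt, stopped at full O-deprotection; filtered under Ar, lyophilised
Reagents that add atoms: none
Why: Hydrogenolysis removes both aryl benzyl ethers and both diphenylmethylene ketals in a neutral medium, where the secondary 4-OH, the ring C–O bonds and the interflavan bond are cleaved much more slowly; no stereocentre is touched.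

**Compound list**
1 | pyrogallol | Oc1cccc(O)c1O | starting material
2 | dichlorodiphenylmethane | ClC(Cl)(c1ccccc1)c1ccccc1 | starting material
3 | 2,2-diphenyl-1,3-benzodioxol-4-ol | Oc1cccc2OC(c3ccccc3)(c3ccccc3)Oc12 | intermediate
4 | 4-(benzyloxy)benzaldehyde | O=Cc1ccc(OCc2ccccc2)cc1 | starting material
5 | ethynylmagnesium bromide | C#C[Mg]Br | starting material
6 | bromomagnesium rac-1-[4-(benzyloxy)phenyl]prop-2-yn-1-olate | C#CC(O[Mg]Br)c1ccc(OCc2ccccc2)cc1 | intermediate (not isolated)
7 | rac-1-[4-(benzyloxy)phenyl]prop-2-yn-1-yl acetate | C#CC(OC(C)=O)c1ccc(OCc2ccccc2)cc1 | intermediate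
8 | 4-{[(1S)-1-[4-(benzyloxy)phenyl]prop-2-yn-1-yl]oxy}-2,2-diphenyl-1,3-benzodioxole | C#C[C@H](Oc1cccc2OC(c3ccccc3)(c3ccccc3)Oc12)c1ccc(OCc2ccccc2)cc1 | intermediate
9 | alpha-oxo gold carbene cation: {(3R)-3-[4-(benzyloxy)phenyl]-3-[(2,2-diphenyl-1,3-benzodioxol-4-yl)oxy]-2-oxopropylidene}gold bound to Me4tBuXPhos, NTf2 counter-ion, same spatial arrangement as 8 | O=C(C=[Au][P+](C(C)(C)C)(C(C)(C)C)c1c(C)c(C)c(C)c(C)c1-c1c(C(C)C)cc(C(C)C)cc1C(C)C)[C@H](Oc1cccc2OC(c3ccccc3)(c3ccccc3)Oc12)c1ccc(OCc2ccccc2)cc1 | intermediate (not isolated)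
10 | (2R)-4'-benzyloxy-7,8-(diphenylmethylenedioxy)flavan-3-one | O=C1Cc2ccc3OC(c4ccccc4)(c4ccccc4)Oc3c2O[C@@H]1c1ccc(OCc2ccccc2)cc1 | intermediate
11 | (2R,3R)-2,3-cis-4'-benzyloxy-7,8-(diphenylmethylenedioxy)flavan-3-ol | O[C@@H]1Cc2ccc3OC(c4ccccc4)(c4ccccc4)Oc3c2O[C@@H]1c1ccc(OCc2ccccc2)cc1 | intermediate
12 | (2R,3R)-4'-benzyloxy-3-hydroxy-7,8-(diphenylmethylenedioxy)flavan-4-ylium 2,3-dichloro-5,6-dicyano-4-hydroxyphenolate (ion pair formed by hydride transfer from C4 of 11 to DDQ) | O[C@@H]1[CH+]c2ccc3OC(c4ccccc4)(c4ccccc4)Oc3c2O[C@@H]1c1ccc(OCc2ccccc2)cc1.[O-]c1c(Cl)c(Cl)c(O)c(C#N)c1C#N | intermediate (not isolated)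
13 | (2R,3R,4S)-2,3-cis-3,4-trans-4'-benzyloxy-7,8-(diphenylmethylenedioxy)flavan-3,4-diol (4β-OH) | O[C@@H]1[C@@H](O)c2ccc3OC(c4ccccc4)(c4ccccc4)Oc3c2O[C@@H]1c1ccc(OCc2ccccc2)cc1 | intermediate
14 | (2R,3S)-2,3-cis-4'-benzyloxy-3-hydroxy-7,8-(diphenylmethylenedioxy)flavan-4-one | O[C@@H]1C(=O)c2ccc3OC(c4ccccc4)(c4ccccc4)Oc3c2O[C@@H]1c1ccc(OCc2ccccc2)cc1 | intermediate
15 | (2R,3R,4R)-2,3-cis-3,4-cis-4'-benzyloxy-7,8-(diphenylmethylenedioxy)flavan-3,4-diol (4α-OH) | O[C@@H]1[C@H](O)c2ccc3OC(c4ccccc4)(c4ccccc4)Oc3c2O[C@@H]1c1ccc(OCc2ccccc2)cc1 | intermediate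
16 | (2R,3R)-4'-benzyloxy-3-hydroxy-7,8-(diphenylmethylenedioxy)flavan-4-ylium trifluoromethanesulfonate (ion pair formed by ionisation of the 4β-OH of 13) | O[C@@H]1[CH+]c2ccc3OC(c4ccccc4)(c4ccccc4)Oc3c2O[C@@H]1c1ccc(OCc2ccccc2)cc1.[O-]S(=O)(=O)C(F)(F)F | intermediate (not isolated)
17 | protected dimer: upper unit 2α-aryl, 3α-OH, 4β-aryl (CIP 2R,3R,4R while protected); lower unit 2α-aryl, 3α-OH, 4α-OH (2R,3R,4R), joined C4(upper)–C6(lower) | O[C@@H]1[C@@H](c2cc3[C@@H](O)[C@@H](O)[C@@H](c4ccc(OCc5ccccc5)cc4)Oc3c3OC(c4ccccc4)(c4ccccc4)Oc23)c2ccc3OC(c4ccccc4)(c4ccccc4)Oc3c2O[C@@H]1c1ccc(OCc2ccccc2)cc1 | intermediate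
18 | epioritin-(4β→6)-epioritin-4α-ol: upper (2R,3R,4S), lower (2R,3R,4R); the upper C4 descriptor changes from 17 by CIP ranking only | Oc1ccc([C@H]2Oc3c(ccc(O)c3O)[C@H](c3cc4c(c(O)c3O)O[C@H](c3ccc(O)cc3)[C@H](O)[C@@H]4O)[C@H]2O)cc1 | target

**Totals**
Total steps: 10. Longest linear sequence: 9 (steps 2 to 10 from 4, or steps 1 and 3 to 10 from 1).

**Three steps most likely to fail**

Step 4. The doubly activated propargylic C–O bond may ionise under (Me4tBuXPhos)AuNTf2, plain hydroarylation may outrun alkyne oxidation on this electron-rich arene, and the flavan-3-one may enolise. The fallback sets out from 8 and comes back at 10. It drops the oxidant and accepts the hydroarylation: Ph3PAuNTf2 (2 mol %) in CH2Cl2 at rt closes the same ring carbon onto the alkyne to give (2S)-4'-benzyloxy-7,8-(diphenylmethylenedioxy)flav-3-ene F1, with C2 untouched. BH3·THF then NaOH/H2O2 places boron at C3 anti to the aryl group and gives (2R,3S)-2,3-trans-4'-benzyloxy-7,8-(diphenylmethylenedioxy)flavan-3-ol F2. Dess–Martin periodinane in CH2Cl2 then gives ketone 10. This costs two extra steps.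

Step 9. Rings of the 7,8-dioxygenated type are known to be sluggish partners, and self-coupling of 13, attack at C5, or further ionisation of the product are possible. The fallback sets out from 13 and comes back at 17. 13 with BnSH (5 equiv) and catalytic TMSOTf in CH2Cl2 at −40 °C gives (2R,3S,4S)-4β-benzylsulfanyl-4'-benzyloxy-7,8-(diphenylmethylenedioxy)flavan-3-ol F3, the thiol capturing the cation of ion pair 16 anti to the 3-OH. F3 and 15 (3 equiv) with AgBF4 in THF at 0 °C then give 17. AgBF4 activates only the C–S bond, so the 4α-OH groups of 15 and of the product cannot ionise and chain growth stops at the dimer.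

Step 3. Both partners are electron-rich, so a racemic ionisation pathway or C-alkylation of the phenol may erode ee or yield. The fallback sets out from 4 and comes back at 8. Zinc-mediated asymmetric alkynylation of 4 (Me2Zn, trimethylsilylacetylene, ProPhenol ligand, Ph3P=O, toluene, 4 °C) gives (S)-1-[4-(benzyloxy)phenyl]-3-(trimethylsilyl)prop-2-yn-1-ol F4. K2CO3 in MeOH gives (R)-1-[4-(benzyloxy)phenyl]prop-2-yn-1-ol F5. Mitsunobu etherification with 3 (PPh3, DIAD, toluene, −20 °C) proceeds with inversion to 8. This costs one extra step.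

**Further compounds**
F1 | step 4 | (2S)-4'-benzyloxy-7,8-(diphenylmethylenedioxy)flav-3-ene | C1=Cc2ccc3OC(c4ccccc4)(c4ccccc4)Oc3c2O[C@@H]1c1ccc(OCc2ccccc2)cc1
F2 | step 4 | (2R,3S)-2,3-trans-4'-benzyloxy-7,8-(diphenylmethylenedioxy)flavan-3-ol | O[C@H]1Cc2ccc3OC(c4ccccc4)(c4ccccc4)Oc3c2O[C@@H]1c1ccc(OCc2ccccc2)cc1
F3 | step 9 | (2R,3S,4S)-4β-benzylsulfanyl-4'-benzyloxy-7,8-(diphenylmethylenedioxy)flavan-3-ol | O[C@@H]1[C@@H](SCc2ccccc2)c2ccc3OC(c4ccccc4)(c4ccccc4)Oc3c2O[C@@H]1c1ccc(OCc2ccccc2)cc1
F4 | step 3 | (S)-1-[4-(benzyloxy)phenyl]-3-(trimethylsilyl)prop-2-yn-1-ol | C[Si](C)(C)C#C[C@@H](O)c1ccc(OCc2ccccc2)cc1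
F5 | step 3 | (R)-1-[4-(benzyloxy)phenyl]prop-2-yn-1-ol | C#C[C@@H](O)c1ccc(OCc2ccccc2)cc1
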